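The two side-chain C2''=C3'' bonds of the 3-methylbut-2-enyl groups on C6 and C8 of ring A are disconnected. These electron-rich alkenes sit ortho to the C5 and C7 hydroxyls and would close to chromans in acid, so they are made last. One double cross-metathesis with 2-methyl-2-butene replaces the terminal CH2 of two allyl groups by C(CH3)2 on the fully unprotected flavanonol. The precursor is (2R,3R)-6,8-diallylaromadendrin, which already holds ring C, both stereocentres and all four free hydroxyls. It is reached by O-allylation and Claisen rearrangement, chalcone formation, asymmetric epoxidation and acid-mediated ring closure.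

Key step: step 8

Remark: the target is the 2,3-trans isomer with C2 = R and C3 = R. Step 1 consumes two equivalents of allyl bromide. Partly O-alkylated species in steps 1 and 3 and partly deprotected species in step 7 arise by repeating one reaction on the next identical group and are not numbered separately.

Step 1
Reactants: 1 2,4,6-trihydroxyacetophenone; 2 allyl bromide
Product: 3 1-[2-hydroxy-4,6-bis(prop-2-enyloxy)phenyl]ethanone
Conditions: allyl bromide (2.2 equiv in all), K2CO3, acetone, reflux
Reagents that add atoms: allyl bromide (second equivalent of 2), C=CCBr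
Why: Two successive Williamson ether syntheses; once the 4-hydroxyl and one ortho-hydroxyl are allylated, the remaining hydroxyl is hydrogen-bonded to the acetyl carbonyl, is the least nucleophilic and should stay free when only about two equivalents of halide are used.

Step 2
Reactants: 3 1-[2-hydroxy-4,6-bis(prop-2-enyloxy)phenyl]ethanone
Product: 5 C-diallylated triol (3,5-diallyl-2,4,6-trihydroxyacetophenone), via mono-rearranged allyl ether 4 (not isolated)
Conditions: PhNEt2, 200 °C, N2
Reagents that add atoms: none
Why: Two successive aromatic Claisen rearrangements ([3,3]-sigmatropic shift, then enolisation) move each allyl group from oxygen to carbon; C3 and C5 are the only unsubstituted ring positions, so the ortho pathway and the ortho-then-Cope (para) pathway converge on the same 3,5-diallyl triol, and the basic solvent suppresses acid-induced ring closure of the new ortho-allylphenols.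

Step 3
Reactants: 5 3,5-diallyl-2,4,6-trihydroxyacetophenone
Product: 6 1-[2,4,6-tris(methoxymethoxy)-3,5-di(prop-2-enyl)phenyl]ethanone
Conditions: NaH, MOMCl (excess), THF–DMF, 0 °C to rt
Reagents that add atoms: chloromethyl methyl ether (MOMCl), COCCl
Why: Exhaustive Williamson-type O-alkylation of the tris-phenoxide with a small, hard electrophile; NaH brings the chelated and flanked hydroxyls into reaction, and complete protection is needed so that no free ortho-phenol can undergo Algar–Flynn–Oyamada-type cyclisation in the later alkaline peroxide step.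

Step 4
Reactants: 7 4-hydroxybenzaldehyde
Product: 8 4-(methoxymethoxy)benzaldehyde
Conditions: MOMCl, K2CO3, acetone, rt
Reagents that add atoms: chloromethyl methyl ether (MOMCl), COCCl
Why: Williamson-type acetal formation on the phenoxide; masking the phenol keeps the aldehyde electrophilic in the aldol step and the enone β-carbon electrophilic in the epoxidation.

Step 5
Reactants: 6 1-[2,4,6-tris(methoxymethoxy)-3,5-di(prop-2-enyl)phenyl]ethanone; 8 4-(methoxymethoxy)benzaldehyde
Product: 10 (E)-3-[4-(methoxymethoxy)phenyl]-1-[2,4,6-tris(methoxymethoxy)-3,5-di(prop-2-enyl)phenyl]prop-2-en-1-one, via aldol adduct 9 (not isolated)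
Conditions: KOH, EtOH–THF–H2O, rt
Reagents that add atoms: none
Why: Claisen–Schmidt condensation (crossed aldol addition of the methyl ketone enolate to the non-enolisable aldehyde, then E1cB dehydration) should give the more stable E-enone; the MOM ethers and the unconjugated allyl groups are inert to KOH at room temperature.

Step 6
Reactants: 10 (E)-chalcone from step 5
Product: 11 [(2R,3S)-3-[4-(methoxymethoxy)phenyl]oxiran-2-yl][2,4,6-tris(methoxymethoxy)-3,5-di(prop-2-enyl)phenyl]methanone
Conditions: poly-L-leucine, urea–H2O2, DBU, THF, rt
Reagents that add atoms: urea–hydrogen peroxide, NC(N)=O.OO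
Why: Juliá–Colonna epoxidation, a Weitz–Scheffer nucleophilic epoxidation (hydroperoxide conjugate addition, then closure of the peroxy-enolate) taking place on the helical L-polypeptide, which should direct oxygen to the enone face that gives the trans (2R,3S)-oxirane and so fixes the later C3; the nucleophilic oxidant does not touch the isolated allyl alkenes.

Step 7
Reactants: 11 (2R,3S)-epoxy ketone from step 6
Product: 13 (2R,3R)-6,8-diallylaromadendrin, via tetrahydroxy epoxy ketone 12 (not isolated)
Conditions: HCl (aq.), MeOH–THF, 50 °C
Reagents that add atoms: none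
Why: Acid-catalysed acetal cleavage followed by intramolecular epoxide opening, in which one of the two equivalent ortho-phenols attacks the benzylic oxirane carbon in a 6-endo sense with inversion (S becomes R at C2) while the carbinol carbon keeps its configuration (R at C3); any cis epimer formed through a benzylic cation is the less stable isomer and can revert to the diequatorial trans ring by reversible opening at C2, and allyl groups, unlike prenyl groups, should not cyclise onto the neighbouring phenols under these conditions.

Step 8
Reactants: 13 (2R,3R)-6,8-diallylaromadendrin; 14 2-methyl-2-butene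
Product: 17 (2R,3R)-6,8-diprenylaromadendrin, via 8-allyl-6-prenylaromadendrin 15 (not isolated), via 6-allyl-8-prenylaromadendrin 16 (not isolated)
Conditions: second-generation Grubbs catalyst RuCl2(H2IMes)(PCy3)(=CHPh) (10 mol %), 2-methyl-2-butene (large excess), 1,4-benzoquinone (10 mol %), CH2Cl2, 35 °C, sealed tube
Reagents that add atoms: none
Why: Olefin cross-metathesis by the Chauvin mechanism: after loss of PCy3 the ruthenium alkylidene forms ruthenacyclobutanes with 2-methyl-2-butene and with each terminal allyl alkene, so the isopropylidene unit is passed to the ArCH2CH= terminus while the CH2 and CHCH3 ends leave as propene. The closest known reaction type is the cross-metathesis of aryl-allyl groups with 2-methyl-2-butene that turns allylphenols into prenylphenols, here run twice on one molecule through the mono-prenyl compounds 15 and 16. No ring is closed and no stereocentre is formed; C2 and C3 are remote from the reacting alkenes and the neutral conditions should leave trans ring C untouched. The selectivities needed are isopropylidene over ethylidene transfer and no allyl-to-propenyl migration: the large excess of the trisubstituted olefin keeps the catalyst loaded with it, any crotyl by-product stays metathesis-active and is driven on to the trisubstituted product, which does not re-enter the cycle, and benzoquinone intercepts ruthenium hydrides. Ring closure between the two allyl groups is geometrically impossible because they are meta to each other on ring A, and homodimerisation is suppressed by dilution in the partner olefin. The free phenols, the C4 ketone and the C3 alcohol are tolerated by the catalyst, which is why every acid step can precede this one.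

Compound list

1 | 2,4,6-trihydroxyacetophenone | CC(=O)c1c(O)cc(O)cc1O | starting material
2 | allyl bromide (3-bromoprop-1-ene) | C=CCBr | starting material
3 | 1-[2-hydroxy-4,6-bis(prop-2-enyloxy)phenyl]ethanone | CC(=O)c1c(O)cc(OCC=C)cc1OCC=C | intermediate
4 | 1-[2,4-dihydroxy-3-(prop-2-enyl)-6-(prop-2-enyloxy)phenyl]ethanone (mono-rearranged ether, drawn as the 3-allyl isomer; a 5-allyl isomer would converge on 5 as well) | CC(=O)c1c(O)c(CC=C)c(O)cc1OCC=C | intermediate (not isolated)
5 | 1-[2,4,6-trihydroxy-3,5-di(prop-2-enyl)phenyl]ethanone (3,5-diallyl-2,4,6-trihydroxyacetophenone) | CC(=O)c1c(O)c(CC=C)c(O)c(CC=C)c1O | intermediate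
6 | 1-[2,4,6-tris(methoxymethoxy)-3,5-di(prop-2-enyl)phenyl]ethanone | CC(=O)c1c(OCOC)c(CC=C)c(OCOC)c(CC=C)c1OCOC | intermediate
7 | 4-hydroxybenzaldehyde | O=Cc1ccc(O)cc1 | starting material
8 | 4-(methoxymethoxy)benzaldehyde | COCOc1ccc(C=O)cc1 | intermediate
9 | 3-hydroxy-3-[4-(methoxymethoxy)phenyl]-1-[2,4,6-tris(methoxymethoxy)-3,5-di(prop-2-enyl)phenyl]propan-1-one (aldol adduct, racemic at the carbinol carbon, which is lost on dehydration) | C=CCc1c(OCOC)c(CC=C)c(OCOC)c(C(=O)CC(O)c2ccc(OCOC)cc2)c1OCOC | intermediate (not isolated)
10 | (E)-3-[4-(methoxymethoxy)phenyl]-1-[2,4,6-tris(methoxymethoxy)-3,5-di(prop-2-enyl)phenyl]prop-2-en-1-one | C=CCc1c(OCOC)c(CC=C)c(OCOC)c(C(=O)/C=C/c2ccc(OCOC)cc2)c1OCOC | intermediate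
11 | [(2R,3S)-3-[4-(methoxymethoxy)phenyl]oxiran-2-yl][2,4,6-tris(methoxymethoxy)-3,5-di(prop-2-enyl)phenyl]methanone (trans-oxirane) | C=CCc1c(OCOC)c(CC=C)c(OCOC)c(C(=O)[C@@H]2O[C@H]2c2ccc(OCOC)cc2)c1OCOC | intermediate
12 | [(2R,3S)-3-(4-hydroxyphenyl)oxiran-2-yl][2,4,6-trihydroxy-3,5-di(prop-2-enyl)phenyl]methanone | C=CCc1c(O)c(CC=C)c(O)c(C(=O)[C@@H]2O[C@H]2c2ccc(O)cc2)c1O | intermediate (not isolated)
13 | (2R,3R)-3,5,7-trihydroxy-2-(4-hydroxyphenyl)-6,8-di(prop-2-enyl)chroman-4-one ((2R,3R)-6,8-diallylaromadendrin, 2,3-trans) | C=CCc1c(O)c(CC=C)c2c(c1O)C(=O)[C@H](O)[C@@H](c1ccc(O)cc1)O2 | intermediate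
14 | 2-methyl-2-butene | CC=C(C)C | starting material
15 | (2R,3R)-3,5,7-trihydroxy-2-(4-hydroxyphenyl)-6-(3-methylbut-2-enyl)-8-(prop-2-enyl)chroman-4-one | CC(C)=CCc1c(O)c(CC=C)c2c(c1O)C(=O)[C@H](O)[C@@H](c1ccc(O)cc1)O2 | intermediate (not isolated)
16 | (2R,3R)-3,5,7-trihydroxy-2-(4-hydroxyphenyl)-8-(3-methylbut-2-enyl)-6-(prop-2-enyl)chroman-4-one | C=CCc1c(O)c(CC=C(C)C)c2c(c1O)C(=O)[C@H](O)[C@@H](c1ccc(O)cc1)O2 | intermediate (not isolated)
17 | (2R,3R)-3,5,7-trihydroxy-2-(4-hydroxyphenyl)-6,8-bis(3-methylbut-2-enyl)chroman-4-one (6,8-diprenylaromadendrin) | CC(C)=CCc1c(O)c(CC=C(C)C)c2c(c1O)C(=O)[C@H](O)[C@@H](c1ccc(O)cc1)O2 | target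

Total step count: 8. Longest linear sequence: 7 steps (steps 1, 2, 3, 5, 6, 7 and 8 from compound 1); step 4 is a one-step branch.

Steps most likely to fail

1. Step 6. The ketone is flanked by two ortho acetal groups and the β-aryl ring is electron-rich, so the peptide-mediated oxygen transfer may be slow and may show poor facial selectivity. Fallback: catalyst control is given up and the racemate is resolved. Setting out from 10, uncatalysed Weitz–Scheffer epoxidation (H2O2, NaOH, MeOH–THF, 0 °C to rt) should give the racemic trans-epoxy ketone F1. The conditions of step 7 should convert it into racemic trans-6,8-diallylaromadendrin F2. Preparative HPLC on a cellulose- or amylose-carbamate chiral stationary phase separates the enantiomers, and the (2R,3R) enantiomer re-enters the route as 13.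

2. Step 7. The oxirane may ionise at the benzylic carbon before the ortho-phenol is free. This would lead to capture by solvent, aroyl migration, 5-exo closure to a benzofuranone, or erosion of the trans to cis preference. Fallback: ring opening and ring closure are separated by using an external sulfur nucleophile. Setting out from 11, BnSH and SnCl4 in CH2Cl2 at −20 °C should open the oxirane at the benzylic carbon and cleave the four acetals. This gives (2S)-3-(benzylsulfanyl)-2-hydroxy-3-(4-hydroxyphenyl)-1-[2,4,6-trihydroxy-3,5-di(prop-2-enyl)phenyl]propan-1-one F3, as a mixture of epimers at the sulfur-bearing carbon. The carbinol carbon is spatially unchanged; its descriptor changes only because sulfur raises the priority of the neighbouring carbon. Thiophilic activation with AgBF4 in CH2Cl2 at 0 °C should then let the ortho-phenol displace the sulfide. The trans ring is expected to predominate and is separated from any cis epimer, and the route is rejoined at 13.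

3. Step 8. The exchange may stop at the mono-prenyl stage, transfer ethylidene (crotyl groups), shift the allyl double bond into conjugation through ruthenium hydrides, or stall because the free ortho-phenols bind the catalyst or the tetrol dissolves poorly. Fallback: the hydroxyls are masked with groups that come off with fluoride instead of acid. Setting out from 13, TBSCl and imidazole in DMF should give the 3,7,4'-tris-O-tert-butyldimethylsilyl ether of 6,8-diallylaromadendrin F4, with the chelated 5-hydroxyl left free. The same metathesis with 14 should give the 3,7,4'-tris-O-tert-butyldimethylsilyl ether of 6,8-diprenylaromadendrin F5. Bu4NF buffered with AcOH in THF at 0 °C removes the silyl groups without acid and returns to the route at 17.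

Further compounds

F1 | step 6 | racemic trans-[3-[4-(methoxymethoxy)phenyl]oxiran-2-yl][2,4,6-tris(methoxymethoxy)-3,5-di(prop-2-enyl)phenyl]methanone (both enantiomers) | C=CCc1c(OCOC)c(CC=C)c(OCOC)c(C(=O)[C@@H]2O[C@H]2c2ccc(OCOC)cc2)c1OCOC.C=CCc1c(OCOC)c(CC=C)c(OCOC)c(C(=O)[C@H]2O[C@@H]2c2ccc(OCOC)cc2)c1OCOC
F2 | step 6 | racemic trans-6,8-diallylaromadendrin (both enantiomers) | C=CCc1c(O)c(CC=C)c2c(c1O)C(=O)[C@H](O)[C@@H](c1ccc(O)cc1)O2.C=CCc1c(O)c(CC=C)c2c(c1O)C(=O)[C@@H](O)[C@H](c1ccc(O)cc1)O2
F3 | step 7 | (2S)-3-(benzylsulfanyl)-2-hydroxy-3-(4-hydroxyphenyl)-1-[2,4,6-trihydroxy-3,5-di(prop-2-enyl)phenyl]propan-1-one (epimers at C3 of the chain) | C=CCc1c(O)c(CC=C)c(O)c(C(=O)[C@H](O)C(SCc2ccccc2)c2ccc(O)cc2)c1O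
F4 | step 8 | (2R,3R)-3,7-bis(tert-butyldimethylsilyloxy)-2-[4-(tert-butyldimethylsilyloxy)phenyl]-5-hydroxy-6,8-di(prop-2-enyl)chroman-4-one | C=CCc1c(O[Si](C)(C)C(C)(C)C)c(CC=C)c2c(c1O)C(=O)[C@H](O[Si](C)(C)C(C)(C)C)[C@@H](c1ccc(O[Si](C)(C)C(C)(C)C)cc1)O2
F5 | step 8 | (2R,3R)-3,7-bis(tert-butyldimethylsilyloxy)-2-[4-(tert-butyldimethylsilyloxy)phenyl]-5-hydroxy-6,8-bis(3-methylbut-2-enyl)chroman-4-one | CC(C)=CCc1c(O[Si](C)(C)C(C)(C)C)c(CC=C(C)C)c2c(c1O)C(=O)[C@H](O[Si](C)(C)C(C)(C)C)[C@@H](c1ccc(O[Si](C)(C)C(C)(C)C)cc1)O2
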